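**Strategy.** With the carbocycle numbered C1 (side chain), C2 (OAc), C3 (C=O), C4 (CH3, epoxide), C5 (epoxide CH) and C6 (CH2), the plan rests on disconnecting C4. The feature used is the C3(=O)–C4(CH3)–C5 unit, an α-methyl enone in disguise. Chloro(methyl)carbene adds to a 1-silyloxycyclopentene that already carries the C1 stereocentre, and the strained 6-chloro-1-silyloxybicyclo[3.1.0]hexane opens to a 2-methylcyclohex-2-enone. One operation gives the six-membered ring, the C3 ketone, the C4 methyl and the C4=C5 alkene that later becomes the epoxide. The precursor derives from (S)-4-silyloxycyclopentenone by cuprate addition, elimination and 1,4-hydrosilylation.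

Key step: step 3

Remark: compounds 1, 2, 14 (pentane solution) and 19 are taken as commercial. Ring atoms keep the numbering C1–C6 above; C7 is the side-chain carbon bearing =CH2 and C8 the carbinol carbon.

**Step 1**
Reactants: 1 (S)-4-[(tert-butyldimethylsilyl)oxy]cyclopent-2-en-1-one; 2 2-bromo-3,3-diethoxyprop-1-ene
Product: 6 (S)-4-(3,3-diethoxyprop-1-en-2-yl)cyclopent-2-en-1-one, via vinyllithium 3 (not isolated), via lithium divinylcuprate 4 (not isolated), via trans silyloxy ketone 5 (not isolated)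
Conditions: 2, n-BuLi, Et2O, −78 °C; CuI, −40 °C; 1, −78 °C; AcOH then DBU, −78 to 23 °C
Reagents that add atoms: none
Why: Bromine–lithium exchange and formation of the Gilman cuprate (monovalent copper) are followed by conjugate addition anti to the silyloxy group, which sets C1 under substrate control, and DBU then removes silanolate from 5 by E1cB elimination to give the enone.

**Step 2**
Reactants: 6 (S)-4-(3,3-diethoxyprop-1-en-2-yl)cyclopent-2-en-1-one
Product: 7 {[(4R)-4-(3,3-diethoxyprop-1-en-2-yl)cyclopent-1-en-1-yl]oxy}triethylsilane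
Conditions: RhCl(PPh3)3 (cat.), Et3SiH, THF, 50 °C
Reagents that add atoms: triethylsilane, CC[SiH](CC)CC
Why: Rhodium-catalysed 1,4-hydrosilylation of an enone with a monohydrosilane fixes the enol ether double bond between C3 and C5, a regiochemistry that deprotonation of the saturated ketone would not guarantee, and touches no stereocentre.

**Step 3**
Reactants: 7 {[(4R)-4-(3,3-diethoxyprop-1-en-2-yl)cyclopent-1-en-1-yl]oxy}triethylsilane; 8 1,1-dichloroethane
Product: 11 (R)-5-(3,3-diethoxyprop-1-en-2-yl)-2-methylcyclohex-2-en-1-one, via carbenoid 9 (not isolated), via chlorocyclopropane 10 (not isolated)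
Conditions: n-BuLi, Et2O, −35 °C; then MeOH, Et3N, reflux
Reagents that add atoms: none
Why: Deprotonation of 8 gives carbenoid 9, which transfers chloro(methyl)carbene to the electron-rich C3=C5 enol ether bond in a [2+1] cycloaddition that closes the three-membered ring of 10 through two new bonds to C4. On heating, chloride leaves with concerted disrotatory cleavage of the C3–C5 bond (cyclopropyl-to-allyl cation electrocyclic opening) pushed by the silyloxy oxygen, and methanol takes the silyl group, so the five-membered ring becomes six-membered with C4 inserted. The closest known reaction type is the halocarbene ring expansion of cyclic silyl enol ethers to 2-substituted cycloalk-2-enones, here in its 1,1-dichloroethane/n-BuLi variant for 2-methyl enones. No new stereocentre survives, since the three cyclopropane centres are destroyed and C1 is not touched. Chemoselectivity for the enol ether over the 1,1-disubstituted alkene is needed and should follow from the much higher nucleophilicity of the silyl enol ether and the deactivating, hindering acetal on the other alkene. Chlorine must also sit on the concave (endo) side of 10 for opening within a six-membered ring, which the usual syn preference of chlorocarbenoids should favour.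

**Step 4**
Reactants: 11 (R)-5-(3,3-diethoxyprop-1-en-2-yl)-2-methylcyclohex-2-en-1-one
Product: 12 (1S,6S)-6-(3,3-diethoxyprop-1-en-2-yl)-3-methyl-2-oxocyclohex-3-en-1-yl acetate
Conditions: Mn(OAc)3·2H2O, benzene, reflux, Dean–Stark
Reagents that add atoms: manganese triacetate, CC(=O)[O-].CC(=O)[O-].CC(=O)[O-].[Mn+3]
Why: Manganese triacetate α′-acetoxylation of an enone acts at C2, the only enolisable α′ position, and should deliver acetate anti to the neighbouring C1 substituent to give the trans (diequatorial) product.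

**Step 5**
Reactants: 12 (1S,6S)-6-(3,3-diethoxyprop-1-en-2-yl)-3-methyl-2-oxocyclohex-3-en-1-yl acetate
Product: 13 (1S,6S)-3-methyl-2-oxo-6-(3-oxoprop-1-en-2-yl)cyclohex-3-en-1-yl acetate
Conditions: PPTS (cat.), acetone/H2O, 40 °C
Reagents that add atoms: water, O
Why: Mild acid hydrolysis of the acetal releases the 2-substituted acrolein while acetate and enone survive, and no stereocentre is affected.

**Step 6**
Reactants: 13 (1S,6S)-3-methyl-2-oxo-6-(3-oxoprop-1-en-2-yl)cyclohex-3-en-1-yl acetate; 14 (−)-B-allyldiisopinocampheylborane (from (+)-α-pinene)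
Product: 16 (1S,6S)-6-[(3S)-3-hydroxyhexa-1,5-dien-2-yl]-3-methyl-2-oxocyclohex-3-en-1-yl acetate, via borinate ester 15 (not isolated)
Conditions: Et2O, −78 °C; then ethanolamine, 0 to 23 °C
Reagents that add atoms: none
Why: Brown allylboration through a chair-like six-membered transition state delivers allyl to the Si face of the aldehyde under reagent control, setting C8 as S, and the aldehyde should react far faster than the hindered enone carbonyl at −78 °C, with ethanolamine freeing the alcohol without peroxide.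

**Step 7**
Reactants: 16 (1S,6S)-6-[(3S)-3-hydroxyhexa-1,5-dien-2-yl]-3-methyl-2-oxocyclohex-3-en-1-yl acetate; 17 2-methylbut-2-ene
Product: 18 (1S,6S)-6-[(3S)-3-hydroxy-6-methylhepta-1,5-dien-2-yl]-3-methyl-2-oxocyclohex-3-en-1-yl acetate
Conditions: second-generation Grubbs catalyst RuCl2(=CHPh)(H2IMes)(PCy3) (cat.), 17/CH2Cl2, 40 °C
Reagents that add atoms: none
Why: Olefin cross-metathesis of the monosubstituted alkene with excess 17 installs the isopropylidene terminus, the 1,1-disubstituted and enone double bonds being too hindered or electron-poor to take part.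

**Step 8**
Reactants: 18 (1S,6S)-6-[(3S)-3-hydroxy-6-methylhepta-1,5-dien-2-yl]-3-methyl-2-oxocyclohex-3-en-1-yl acetate; 19 angelic acid, (Z)-2-methylbut-2-enoic acid
Product: 21 (3S)-2-[(1S,2S)-2-acetoxy-4-methyl-3-oxocyclohex-4-en-1-yl]-6-methylhepta-1,5-dien-3-yl (Z)-2-methylbut-2-enoate, via mixed anhydride 20 (not isolated)
Conditions: 19, 2,4,6-trichlorobenzoyl chloride, Et3N, toluene, 23 °C; then 18, 80 °C
Reagents that add atoms: none
Why: Yamaguchi esterification through mixed anhydride 20 without a nucleophilic catalyst should acylate the hindered allylic alcohol while keeping the Z geometry of the angelate.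

**Step 9**
Reactants: 21 (3S)-2-[(1S,2S)-2-acetoxy-4-methyl-3-oxocyclohex-4-en-1-yl]-6-methylhepta-1,5-dien-3-yl (Z)-2-methylbut-2-enoate
Product: 22 (3S)-2-[(1S,2S,3S)-2-acetoxy-3-hydroxy-4-methylcyclohex-4-en-1-yl]-6-methylhepta-1,5-dien-3-yl (Z)-2-methylbut-2-enoate
Conditions: NaBH4, CeCl3·7H2O, MeOH, −78 °C
Reagents that add atoms: none
Why: In this Luche 1,2-reduction hydride should attack the enone carbonyl axially on the half-chair with both ring substituents equatorial, giving the equatorial C3 alcohol cis to the C1 side chain and trans to the C2 acetate, with the esters untouched.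

**Step 10**
Reactants: 22 (3S)-2-[(1S,2S,3S)-2-acetoxy-3-hydroxy-4-methylcyclohex-4-en-1-yl]-6-methylhepta-1,5-dien-3-yl (Z)-2-methylbut-2-enoate
Product: 23 (3S)-2-[(1R,2R,3S,4S,6S)-3-acetoxy-2-hydroxy-1-methyl-7-oxabicyclo[4.1.0]heptan-4-yl]-6-methylhepta-1,5-dien-3-yl (Z)-2-methylbut-2-enoate
Conditions: VO(acac)2 (cat.), t-BuOOH (decane), CH2Cl2, 0 to 23 °C
Reagents that add atoms: tert-butyl hydroperoxide, CC(C)(C)OO
Why: Vanadium-catalysed hydroxyl-directed epoxidation delivers oxygen to C4=C5 from the face of the coordinated C3 hydroxyl, which is cis to the C1 side chain and trans to the acetate, and leaves the isolated and ester-conjugated alkenes alone.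

**Step 11**
Reactants: 23 (3S)-2-[(1R,2R,3S,4S,6S)-3-acetoxy-2-hydroxy-1-methyl-7-oxabicyclo[4.1.0]heptan-4-yl]-6-methylhepta-1,5-dien-3-yl (Z)-2-methylbut-2-enoate
Product: 24 (3S)-2-[(1S,3S,4S,6S)-3-acetoxy-1-methyl-2-oxo-7-oxabicyclo[4.1.0]heptan-4-yl]-6-methylhepta-1,5-dien-3-yl (Z)-2-methylbut-2-enoate
Conditions: Dess–Martin periodinane, CH2Cl2, 0 to 23 °C
Reagents that add atoms: none
Why: Dess–Martin oxidation converts the secondary alcohol into the C3 ketone under near-neutral conditions that should neither epimerise C2 nor open the epoxide.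

**Compound list**
1 | (S)-4-[(tert-butyldimethylsilyl)oxy]cyclopent-2-en-1-one | O=C1C=C[C@@H](O[Si](C)(C)C(C)(C)C)C1 | starting material
2 | 2-bromo-3,3-diethoxyprop-1-ene | C=C(Br)C(OCC)OCC | starting material
3 | (3,3-diethoxyprop-1-en-2-yl)lithium | [Li]C(=C)C(OCC)OCC | intermediate
4 | lithium bis(3,3-diethoxyprop-1-en-2-yl)cuprate, LiCuR2 (monovalent copper) | [Li+].CCOC(OCC)C(=C)[Cu-]C(=C)C(OCC)OCC | intermediate
5 | (3R,4S)-4-[(tert-butyldimethylsilyl)oxy]-3-(3,3-diethoxyprop-1-en-2-yl)cyclopentan-1-one | C=C(C(OCC)OCC)[C@@H]1[C@@H](O[Si](C)(C)C(C)(C)C)CC(=O)C1 | intermediate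
6 | (S)-4-(3,3-diethoxyprop-1-en-2-yl)cyclopent-2-en-1-one | C=C(C(OCC)OCC)[C@@H]1C=CC(=O)C1 | intermediate
7 | {[(4R)-4-(3,3-diethoxyprop-1-en-2-yl)cyclopent-1-en-1-yl]oxy}triethylsilane | C=C(C(OCC)OCC)[C@@H]1CC=C(O[Si](CC)(CC)CC)C1 | intermediate
8 | 1,1-dichloroethane | CC(Cl)Cl | starting material
9 | 1,1-dichloroethyllithium | CC(Cl)(Cl)[Li] | intermediate
10 | 6-chloro-3-(3,3-diethoxyprop-1-en-2-yl)-6-methyl-1-[(triethylsilyl)oxy]bicyclo[3.1.0]hexane (side-chain centre as in 7, diastereomer mixture at the cyclopropane carbons) | C=C(C(OCC)OCC)[C@@H]1CC2C(C)(Cl)C2(O[Si](CC)(CC)CC)C1 | intermediate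
11 | (R)-5-(3,3-diethoxyprop-1-en-2-yl)-2-methylcyclohex-2-en-1-one | C=C(C(OCC)OCC)[C@@H]1CC=C(C)C(=O)C1 | intermediate
12 | (1S,6S)-6-(3,3-diethoxyprop-1-en-2-yl)-3-methyl-2-oxocyclohex-3-en-1-yl acetate | C=C(C(OCC)OCC)[C@@H]1CC=C(C)C(=O)[C@H]1OC(C)=O | intermediate
13 | (1S,6S)-3-methyl-2-oxo-6-(3-oxoprop-1-en-2-yl)cyclohex-3-en-1-yl acetate | C=C(C=O)[C@@H]1CC=C(C)C(=O)[C@H]1OC(C)=O | intermediate
14 | (−)-B-allyldiisopinocampheylborane | C=CCB([C@@H]1C[C@@H]2C[C@H]([C@H]1C)C2(C)C)[C@@H]1C[C@@H]2C[C@H]([C@H]1C)C2(C)C | starting material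
15 | O-(diisopinocampheylboryl) derivative of 16 | C=C([C@H](CC=C)OB([C@@H]2C[C@@H]3C[C@H]([C@H]2C)C3(C)C)[C@@H]2C[C@@H]3C[C@H]([C@H]2C)C3(C)C)[C@@H]1CC=C(C)C(=O)[C@H]1OC(C)=O | intermediate
16 | (1S,6S)-6-[(3S)-3-hydroxyhexa-1,5-dien-2-yl]-3-methyl-2-oxocyclohex-3-en-1-yl acetate | C=C([C@H](CC=C)O)[C@@H]1CC=C(C)C(=O)[C@H]1OC(C)=O | intermediate
17 | 2-methylbut-2-ene | CC=C(C)C | starting material
18 | (1S,6S)-6-[(3S)-3-hydroxy-6-methylhepta-1,5-dien-2-yl]-3-methyl-2-oxocyclohex-3-en-1-yl acetate | C=C([C@H](CC=C(C)C)O)[C@@H]1CC=C(C)C(=O)[C@H]1OC(C)=O | intermediate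
19 | angelic acid, (Z)-2-methylbut-2-enoic acid | C/C=C(/C)C(=O)O | starting material
20 | (Z)-2-methylbut-2-enoic 2,4,6-trichlorobenzoic anhydride | C/C=C(/C)C(=O)OC(=O)c1c(Cl)cc(Cl)cc1Cl | intermediate
21 | (3S)-2-[(1S,2S)-2-acetoxy-4-methyl-3-oxocyclohex-4-en-1-yl]-6-methylhepta-1,5-dien-3-yl (Z)-2-methylbut-2-enoate | C=C([C@H](CC=C(C)C)OC(=O)/C(C)=C\C)[C@@H]1CC=C(C)C(=O)[C@H]1OC(C)=O | intermediate
22 | (3S)-2-[(1S,2S,3S)-2-acetoxy-3-hydroxy-4-methylcyclohex-4-en-1-yl]-6-methylhepta-1,5-dien-3-yl (Z)-2-methylbut-2-enoate | C=C([C@H](CC=C(C)C)OC(=O)/C(C)=C\C)[C@@H]1CC=C(C)[C@H](O)[C@H]1OC(C)=O | intermediate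
23 | (3S)-2-[(1R,2R,3S,4S,6S)-3-acetoxy-2-hydroxy-1-methyl-7-oxabicyclo[4.1.0]heptan-4-yl]-6-methylhepta-1,5-dien-3-yl (Z)-2-methylbut-2-enoate | C=C([C@H](CC=C(C)C)OC(=O)/C(C)=C\C)[C@@H]1C[C@@H]2O[C@]2(C)[C@H](O)[C@H]1OC(C)=O | intermediate
24 | (3S)-2-[(1S,3S,4S,6S)-3-acetoxy-1-methyl-2-oxo-7-oxabicyclo[4.1.0]heptan-4-yl]-6-methylhepta-1,5-dien-3-yl (Z)-2-methylbut-2-enoate | C=C([C@H](CC=C(C)C)OC(=O)/C(C)=C\C)[C@@H]1C[C@@H]2O[C@]2(C)C(=O)[C@H]1OC(C)=O | target

**Total step count:** 11. **Longest linear sequence:** 11 steps (from 1).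

**Steps most likely to fail**

Step 3. Carbene transfer may lack chemoselectivity, or chlorine may end up on the convex face so that ring opening stalls. Fallback: setting out from 7, dibromocarbene (CHBr3, KOt-Bu, pentane, −20 °C) should give the dibromocyclopropane 6,6-dibromo-3-(3,3-diethoxyprop-1-en-2-yl)-1-[(triethylsilyl)oxy]bicyclo[3.1.0]hexane F1, in which one bromine is necessarily endo. On warming it should open to (R)-2-bromo-5-(3,3-diethoxyprop-1-en-2-yl)cyclohex-2-en-1-one F2. Suzuki–Miyaura methylation (methylboronic acid, PdCl2(dppf), K3PO4, dioxane/H2O, 80 °C) should then return to the route at 11.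

Step 4. The acetal may be lost under the hot conditions that release acetic acid, or the trans selectivity may erode. Fallback: setting out from 11, kinetic enolisation with LDA (THF, −78 °C) and oxygen transfer from 2-(phenylsulfonyl)-3-phenyloxaziridine should give (5S,6S)-5-(3,3-diethoxyprop-1-en-2-yl)-6-hydroxy-2-methylcyclohex-2-en-1-one F3. Acetylation (Ac2O, pyridine, DMAP) should rejoin the route at 12.

Step 6. Facial selectivity may erode if reagent and substrate preferences oppose each other, and addition to the ring ketone may compete. Fallback: setting out from 13, the enantiomeric borane, (+)-B-allyldiisopinocampheylborane, would then be the matched reagent and should give, through the O-(diisopinocampheylboryl) ester F4, the C8 epimer (1S,6S)-6-[(3R)-3-hydroxyhexa-1,5-dien-2-yl]-3-methyl-2-oxocyclohex-3-en-1-yl acetate F5. Cross-metathesis with 17 as in step 7 should give (1S,6S)-6-[(3R)-3-hydroxy-6-methylhepta-1,5-dien-2-yl]-3-methyl-2-oxocyclohex-3-en-1-yl acetate F6. Mitsunobu esterification with 19 (PPh3, DIAD, toluene, 0 °C) should invert C8 and rejoin the route at 21.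

**Further compounds**
F1 | step 3 | 6,6-dibromo-3-(3,3-diethoxyprop-1-en-2-yl)-1-[(triethylsilyl)oxy]bicyclo[3.1.0]hexane | C=C(C(OCC)OCC)[C@@H]1CC2C(Br)(Br)C2(O[Si](CC)(CC)CC)C1
F2 | step 3 | (R)-2-bromo-5-(3,3-diethoxyprop-1-en-2-yl)cyclohex-2-en-1-one | C=C(C(OCC)OCC)[C@@H]1CC=C(Br)C(=O)C1
F3 | step 4 | (5S,6S)-5-(3,3-diethoxyprop-1-en-2-yl)-6-hydroxy-2-methylcyclohex-2-en-1-one | C=C(C(OCC)OCC)[C@@H]1CC=C(C)C(=O)[C@H]1O
F4 | step 6 | O-(diisopinocampheylboryl) derivative of F5 (borane from (−)-α-pinene) | C=C([C@@H](CC=C)OB([C@H]2C[C@H]3C[C@@H]([C@@H]2C)C3(C)C)[C@H]2C[C@H]3C[C@@H]([C@@H]2C)C3(C)C)[C@@H]1CC=C(C)C(=O)[C@H]1OC(C)=O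
F5 | step 6 | (1S,6S)-6-[(3R)-3-hydroxyhexa-1,5-dien-2-yl]-3-methyl-2-oxocyclohex-3-en-1-yl acetate | C=C([C@@H](CC=C)O)[C@@H]1CC=C(C)C(=O)[C@H]1OC(C)=O
F6 | step 6 | (1S,6S)-6-[(3R)-3-hydroxy-6-methylhepta-1,5-dien-2-yl]-3-methyl-2-oxocyclohex-3-en-1-yl acetate | C=C([C@@H](CC=C(C)C)O)[C@@H]1CC=C(C)C(=O)[C@H]1OC(C)=O
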